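**Strategy**

The γ-butyrolactone ring is disconnected at the bond between its carbonyl carbon C2 and the α-carbon C3, together with the bond from the C3 methylene to the trimethoxyphenyl ring. The route exploits the fact that C3 carries an exocyclic CH2–aryl group next to the lactone carbonyl: an alkoxycarbonyl radical, made by photoredox oxidation of a homoallylic hydrogen oxalate, closes 5-exo-trig onto a vinyl group (C2–C3), and the resulting primary radical on the exocyclic carbon is arylated by nickel with 5-bromo-1,2,3-trimethoxybenzene. The C4 stereocentre, set by Evans alkylation, directs C3 trans. The precursor is an open-chain (R)-2-benzylbut-3-enyl oxalate with neither lactone nor trimethoxyphenyl ring.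

Key step: step 6

Assumption: compounds 1, 2, 5, 10 and 13 are taken as commercial. The lactone is numbered C2 (carbonyl), C3 (α-carbon), C4 (β-carbon), C5 (OCH2); the target is the (3R,4R) trans isomer.

**Route**

Step 1
Reactants: 1 (R)-4-benzyloxazolidin-2-one; 2 (E)-but-2-enoyl chloride
Product: 4 (R)-4-benzyl-3-[(E)-but-2-enoyl]oxazolidin-2-one, via lithium oxazolidinide 3 (not isolated)
Conditions: n-BuLi, THF, −78 °C; then 2, −78 → 0 °C
Reagents that add atoms: none
Why: N-acylation of the lithiated Evans auxiliary by the acid chloride; the (E)-alkene and the auxiliary stereocentre are not touched.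

Step 2
Reactants: 5 [4-(benzyloxy)-3-methoxyphenyl]methanol
Product: 6 1-(benzyloxy)-4-(bromomethyl)-2-methoxybenzene
Conditions: PBr3, Et2O, 0 °C; used crude at once
Reagents that add atoms: phosphorus tribromide, BrP(Br)Br
Why: Bromination of an electron-rich benzylic alcohol through its phosphite ester and bromide displacement; the aryl benzyl ether should survive the short cold exposure.

Step 3
Reactants: 4 (R)-4-benzyl-3-[(E)-but-2-enoyl]oxazolidin-2-one; 6 1-(benzyloxy)-4-(bromomethyl)-2-methoxybenzene
Product: 8 (R)-4-benzyl-3-[(2R)-2-[4-(benzyloxy)-3-methoxybenzyl]but-3-enoyl]oxazolidin-2-one, via sodium dienolate 7 (not isolated)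
Conditions: NaHMDS (1.05 equiv), THF, −78 °C; then 6, −78 → −45 °C; AcOH quench at −78 °C
Reagents that add atoms: none
Why: Evans asymmetric alkylation in its deconjugative form: γ-deprotonation of the s-cis enoyl imide gives the chelated (Z)-sodium dienolate, which is benzylated at the α-carbon on the face opposite the auxiliary benzyl group, setting the (R) centre that becomes C4 of the lactone.

Step 4
Reactants: 8 (R)-4-benzyl-3-[(2R)-2-[4-(benzyloxy)-3-methoxybenzyl]but-3-enoyl]oxazolidin-2-one
Product: 9 (2R)-2-[4-(benzyloxy)-3-methoxybenzyl]but-3-en-1-ol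
Conditions: LiBH4, MeOH (1 equiv), Et2O, 0 °C
Reagents that add atoms: none
Why: Reductive cleavage of the N-acyl oxazolidinone at the exocyclic carbonyl by LiBH4 gives the primary alcohol and frees the auxiliary; the non-basic hydride should leave the α-stereocentre and the β,γ-alkene in place.

Step 5
Reactants: 9 (2R)-2-[4-(benzyloxy)-3-methoxybenzyl]but-3-en-1-ol; 10 oxalyl chloride
Product: 12 2-{[(2R)-2-[4-(benzyloxy)-3-methoxybenzyl]but-3-en-1-yl]oxy}-2-oxoacetic acid, via chlorooxoacetate ester 11 (not isolated)
Conditions: 9 added to (COCl)2 (2 equiv), Et2O, 0 °C → rt; then H2O, 0 °C; used crude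
Reagents that add atoms: water, O
Why: Acylation of the primary alcohol by excess oxalyl chloride and hydrolysis of the remaining acid chloride is the standard preparation of alkyl hydrogen oxalates; the excess of oxalyl chloride suppresses the dialkyl oxalate.

Step 6
Reactants: 12 2-{[(2R)-2-[4-(benzyloxy)-3-methoxybenzyl]but-3-en-1-yl]oxy}-2-oxoacetic acid; 13 5-bromo-1,2,3-trimethoxybenzene
Product: 15 (3R,4R)-4-[4-(benzyloxy)-3-methoxybenzyl]-3-(3,4,5-trimethoxybenzyl)dihydrofuran-2(3H)-one, via cesium oxalate 14 (not isolated)
Conditions: Ir[dF(CF3)ppy]2(dtbbpy)PF6 (1 mol %), NiBr2·glyme (5 mol %), dtbbpy (5 mol %), CsHCO3 (1.5 equiv), 13 (1.5 equiv), degassed DME/DMSO, blue LEDs (450 nm), 25 °C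
Reagents that add atoms: none
Why: CsHCO3 turns 12 into cesium oxalate 14, the photoexcited trivalent iridium complex oxidizes its carboxylate, loss of CO2 gives the alkoxycarbonyl radical, this radical adds to the internal carbon of the vinyl group to form the C2–C3 bond, and the primary radical left on the exocyclic CH2 is captured by the divalent arylnickel bromide made from 13 and zerovalent nickel, after which reductive elimination from trivalent nickel forms the CH2–aryl bond and the reduced iridium complex returns nickel to the zerovalent state. The closest known reaction type is the photoredox/nickel alkoxycarbonyl radical cyclization–cross-coupling cascade of homoallylic oxalates with aryl halides, itself a descendant of tin hydride cyclizations of alkoxycarbonyl radicals from selenocarbonates. The lactone ring closes in the 5-exo-trig mode. The new C3 stereocentre is controlled by the C4 stereocentre of the substrate: in the chair-like transition state the allylic aryl-CH2 group lies pseudo-equatorial, so the two benzylic arms end up trans, which gives the (3R,4R) lactone and is also the thermodynamically preferred arrangement (a minor cis isomer could be converged by epimerization at C3 with DBU). The step needs ring closure to be faster than loss of a second CO2 and than direct capture of the alkoxycarbonyl radical by nickel; the primary alkoxy group (slow decarboxylation), the unhindered terminal alkene five atoms away and a low nickel loading secure this. The benzyl ether keeps the phenol out of reach of the photo-oxidant.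

Step 7
Reactants: 15 (3R,4R)-4-[4-(benzyloxy)-3-methoxybenzyl]-3-(3,4,5-trimethoxybenzyl)dihydrofuran-2(3H)-one
Product: 16 hernanol
Conditions: H2 (1 atm), 10% Pd/C, EtOAc/MeOH, rt
Reagents that add atoms: none
Why: Hydrogenolysis of the aryl benzyl ether over Pd/C under neutral conditions frees the phenol; the lactone, the methyl ethers and both stereocentres should be inert.

**Compound list**

1 | (R)-4-benzyloxazolidin-2-one | O=C1N[C@H](Cc2ccccc2)CO1 | starting material
2 | (E)-but-2-enoyl chloride (crotonoyl chloride) | C/C=C/C(Cl)=O | starting material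
3 | lithium (R)-4-benzyl-2-oxooxazolidin-3-ide | [Li+].O=C1[N-][C@H](Cc2ccccc2)CO1 | intermediate
4 | (R)-4-benzyl-3-[(E)-but-2-enoyl]oxazolidin-2-one | C/C=C/C(=O)N1[C@H](Cc2ccccc2)COC1=O | intermediate
5 | [4-(benzyloxy)-3-methoxyphenyl]methanol | COc1cc(CO)ccc1OCc1ccccc1 | starting material
6 | 1-(benzyloxy)-4-(bromomethyl)-2-methoxybenzene | COc1cc(CBr)ccc1OCc1ccccc1 | intermediate
7 | sodium (Z)-dienolate of 4 | [Na+].C=C/C=C(\[O-])N1[C@H](Cc2ccccc2)COC1=O | intermediate
8 | (R)-4-benzyl-3-[(2R)-2-[4-(benzyloxy)-3-methoxybenzyl]but-3-enoyl]oxazolidin-2-one | COc1cc(C[C@H](C=C)C(=O)N2[C@H](Cc3ccccc3)COC2=O)ccc1OCc1ccccc1 | intermediate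
9 | (2R)-2-[4-(benzyloxy)-3-methoxybenzyl]but-3-en-1-ol | COc1cc(C[C@H](C=C)CO)ccc1OCc1ccccc1 | intermediate
10 | oxalyl chloride | O=C(Cl)C(=O)Cl | starting material
11 | (2R)-2-[4-(benzyloxy)-3-methoxybenzyl]but-3-en-1-yl chlorooxoacetate | COc1cc(C[C@H](C=C)COC(=O)C(=O)Cl)ccc1OCc1ccccc1 | intermediate
12 | 2-{[(2R)-2-[4-(benzyloxy)-3-methoxybenzyl]but-3-en-1-yl]oxy}-2-oxoacetic acid (hydrogen oxalate) | COc1cc(C[C@H](C=C)COC(=O)C(=O)O)ccc1OCc1ccccc1 | intermediate
13 | 5-bromo-1,2,3-trimethoxybenzene | COc1cc(Br)cc(OC)c1OC | starting material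
14 | cesium salt of 12 (cesium oxalate) | [Cs+].COc1cc(C[C@H](C=C)COC(=O)C(=O)[O-])ccc1OCc1ccccc1 | intermediate
15 | (3R,4R)-4-[4-(benzyloxy)-3-methoxybenzyl]-3-(3,4,5-trimethoxybenzyl)dihydrofuran-2(3H)-one | COc1cc(C[C@H]2COC(=O)[C@@H]2Cc2cc(OC)c(OC)c(OC)c2)ccc1OCc1ccccc1 | intermediate
16 | hernanol, (3R,4R)-4-(4-hydroxy-3-methoxybenzyl)-3-(3,4,5-trimethoxybenzyl)dihydrofuran-2(3H)-one | COc1cc(C[C@H]2COC(=O)[C@@H]2Cc2cc(OC)c(OC)c(OC)c2)ccc1O | target

**Summary**

Total step count: 7. Longest linear sequence: 6 steps (step 1 or step 2, then steps 3 to 7).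

**Steps most likely to fail**

Step 6. The alkoxycarbonyl radical may be captured by nickel before it cyclizes, the alkylnickel intermediate may undergo β-hydride elimination, or oxidative addition of the electron-rich aryl bromide may be too slow to keep pace with radical generation. Fallback: from alcohol 9, cross-metathesis with 3,4,5-trimethoxystyrene (C=Cc1cc(OC)c(OC)c(OC)c1; second-generation Hoveyda–Grubbs catalyst, CH2Cl2, 40 °C) would give (2R,3E)-2-[4-(benzyloxy)-3-methoxybenzyl]-4-(3,4,5-trimethoxyphenyl)but-3-en-1-ol F1, in which the aryl ring is already in place. Phosgene/pyridine would convert it into the chloroformate F2, and PhSeH/pyridine into the Se-phenyl selenocarbonate F3. Slow addition of Bu3SnH with AIBN in benzene at 80 °C would then generate the same alkoxycarbonyl radical, which closes 5-exo-trig onto the styrene to form the C2–C3 bond; the benzylic radical is reduced by the tin hydride. The sequence returns to the route at lactone 15.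

Step 3. The dienolate may alkylate in part at the γ-carbon, and the doubly activated α-proton of the product may be removed by residual base, leading to reconjugation of the alkene and erosion of the diastereomeric purity. Fallback: from bromide 6, alkylation of diethyl malonate (NaH, THF) would give diethyl 2-[4-(benzyloxy)-3-methoxybenzyl]malonate F4, and LiAlH4 would reduce it to 2-[4-(benzyloxy)-3-methoxybenzyl]propane-1,3-diol F5. Lipase desymmetrization (Amano lipase PS with vinyl acetate, or the complementary enzymatic hydrolysis of the diacetate, whichever mode delivers the required enantiomer) would give (R)-monoacetate F6. Buffered Dess–Martin oxidation would give the (S)-aldehyde F7, which is methylenated without base (Zn, CH2Br2, TiCl4) to (R)-homoallyl acetate F8. Methanolysis (K2CO3, MeOH) returns to the route at alcohol 9.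

Step 5. Double acylation to the dialkyl oxalate, or hydrolytic loss of the half-ester during the aqueous quench, would leave material that cannot be purified by chromatography and would carry impurities into the key step. Fallback: from alcohol 9, acylation with tert-butyl chlorooxoacetate (Et3N, DMAP, CH2Cl2, 0 °C) would give the chromatographable mixed tert-butyl oxalate F9. Acidolysis of the tert-butyl ester (TFA, CH2Cl2, 0 °C, with 1,3-dimethoxybenzene as cation scavenger) returns to the route at hydrogen oxalate 12.

**Further compounds**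

F1 | step 6 | (2R,3E)-2-[4-(benzyloxy)-3-methoxybenzyl]-4-(3,4,5-trimethoxyphenyl)but-3-en-1-ol | COc1cc(C[C@H](/C=C/c2cc(OC)c(OC)c(OC)c2)CO)ccc1OCc1ccccc1
F2 | step 6 | (2R,3E)-2-[4-(benzyloxy)-3-methoxybenzyl]-4-(3,4,5-trimethoxyphenyl)but-3-en-1-yl chloroformate | COc1cc(C[C@H](/C=C/c2cc(OC)c(OC)c(OC)c2)COC(=O)Cl)ccc1OCc1ccccc1
F3 | step 6 | O-[(2R,3E)-2-[4-(benzyloxy)-3-methoxybenzyl]-4-(3,4,5-trimethoxyphenyl)but-3-en-1-yl] Se-phenyl selenocarbonate | COc1cc(C[C@H](/C=C/c2cc(OC)c(OC)c(OC)c2)COC(=O)[Se]c2ccccc2)ccc1OCc1ccccc1
F4 | step 3 | diethyl 2-[4-(benzyloxy)-3-methoxybenzyl]malonate | CCOC(=O)C(Cc1ccc(OCc2ccccc2)c(OC)c1)C(=O)OCC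
F5 | step 3 | 2-[4-(benzyloxy)-3-methoxybenzyl]propane-1,3-diol | COc1cc(CC(CO)CO)ccc1OCc1ccccc1
F6 | step 3 | (2R)-2-[4-(benzyloxy)-3-methoxybenzyl]-3-hydroxypropyl acetate | COc1cc(C[C@H](CO)COC(C)=O)ccc1OCc1ccccc1
F7 | step 3 | (2S)-2-[4-(benzyloxy)-3-methoxybenzyl]-3-oxopropyl acetate | COc1cc(C[C@H](C=O)COC(C)=O)ccc1OCc1ccccc1
F8 | step 3 | (2R)-2-[4-(benzyloxy)-3-methoxybenzyl]but-3-en-1-yl acetate | COc1cc(C[C@H](C=C)COC(C)=O)ccc1OCc1ccccc1
F9 | step 5 | (2R)-2-[4-(benzyloxy)-3-methoxybenzyl]but-3-en-1-yl tert-butyl oxalate | COc1cc(C[C@H](C=C)COC(=O)C(=O)OC(C)(C)C)ccc1OCc1ccccc1
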